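Numbering used below: isoflavone numbering for the core (ring A = C5–C8a carbocycle, ring C = pyranone, ring B = C1'–C6'); side chain C1'' (benzylic CH2), C2'' (carbinol), C3''=C4'' (alkene), C5'' (methyl).

## The problem

Target 11 is genistein carrying on C3' of ring B a five-carbon chain made of the benzylic C1''H2, the carbinol carbon C2'' and an isopropenyl group (C3''=C4'' with methyl C5''). The flat isoflavone core is available in one operation from a phenol and an arylacetic acid, so the real difficulty is the chain: two C–C bonds (C3'–C1'' and C2''–C3''), an oxygen on C2'' and the single stereocentre C2'' (R). There is no second stereo element, and the nearest group, the 4'-oxygen, cannot direct anything reliably, so C2'' must be set by a chiral catalyst or reagent. The finished chain is fragile: a secondary allylic alcohol beside a free ortho phenol ionises or cyclises under acid, and the 1,1-disubstituted alkene rules out hydrogenolysis. The core is fragile too: ring C is opened at C2 by hydroxide and carbon nucleophiles and is attacked by basic peroxide, and the 5-OH, hydrogen-bonded to C4=O, is hard to mask and its ethers leave easily. Electrophilic substitution of the polyphenol goes to ring A (C6, C8), so a handle on C3' has to be bought in place. The enabling feature is the pattern aryl carbon C3' / two-carbon unit C1''–C2'' with a heteroatom on C2'' / alkenyl group on C2'': a conjunctive coupling builds exactly this from an aryl halide, a vinylboron unit and a migrating alkenyl group and leaves boron where the hydroxyl belongs, while the 1,1-disubstitution of the isopropenyl group tells the two alkenyl groups on boron apart.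

## Retrosynthesis

**11 ⇒ 10.** The three O–Si bonds at O5, O7 and O4' are cut. Methyl ethers would need Lewis acids, benzyl ethers hydrogen and acetals protic acid, all of which endanger the allylic alcohol or the alkene; silyl ethers leave with buffered fluoride. Tris-silyl ether 10 is no simpler in skeleton, but its phenols are inert to organometallic chemistry. The forward step only has to be complete at all three oxygens without generating free phenoxide.

**10 ⇒ 9.** The C2''–O bond is traced back to a C2''–B bond in allylic pinacol boronate 9. Oxidation at boron is stereospecific (retention) and raises no regiochemical question, because the alkene is already in its final place. The neighbouring cuts are weaker: adding an isopropenyl nucleophile to an arylacetaldehyde needs an enolisable aldehyde and a separate chiral controller, and isomerising a prenyl epoxide must choose between methyl and benzylic protons. The forward step needs an oxidant that attacks boron faster than C2 of the chromone.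

**9 ⇒ 5 + 6 + 7 (through borate 8).** Two bonds are cut at once, C3'–C1'' and C2''–C3''. The chain falls into aryl bromide 5, isopropenylboronic ester 6 and vinylmagnesium bromide 7, and the stereocentre arises in the same event. Cutting only C3'–C1'' (a prenyl or allyl coupling) would leave both the oxygen and the stereocentre for later steps. Precursor 5 is achiral and carries no side chain. The forward reaction must make the vinyl group the acceptor and the isopropenyl group the migrating group, select one alkene face, tolerate the chromone, and accept an aryl bromide flanked by a bulky silyloxy group.

**5 ⇒ 4.** Three O–Si bonds are cut again. All phenols of 3'-bromogenistein 4 must be capped, the chelated 5-OH included, because borate 8 and any trace of 7 do not tolerate acidic O–H. The forward step therefore needs a silylating agent strong enough for the hydrogen-bonded hydroxyl.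

**4 ⇒ 1 + 2 (through deoxybenzoin 3).** The aryl ketone bond C4–C4a and the two bonds to C2 (C2–C3, C2–O1) are cut; C2 comes from a formamide-derived one-carbon electrophile. Phloroglucinol 1 is symmetrical, so acylation and ring closure each give one isomer, and acid 2 already has bromine ortho to the hydroxyl. A cross-coupling of a 3-halochromone with an arylboron reagent would be longer and would put a second halogen into play. Late bromination would go to ring A. The forward reaction has to deliver acylation and ring closure in one flask.

## Roads not taken

**Alternative 1:** The cut is the C4–C4a bond of ring C. The aryloxyacrylic acid A2 is cyclised in P2O5/CH3SO3H; its acylium carbon attacks the dimethoxyphenoxy ring ortho to the ether oxygen and gives the trimethyl ether A1.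
- Merits: both ortho positions are equivalent, so the closure is regiochemically clean. Methyl ethers would pass through a borate coupling without the fragile 5-O-silyl group of the chosen plan, which is a real advantage.
- Weak points: A2 must be made as the Z isomer over several steps. The stereocentre is not addressed at all. Three aryl methyl ethers cannot be removed at the end without destroying the allylic alcohol, so demethylation would have to precede the side chain and lead back to 4 by a much longer path.
- Comparison: the chosen plan reaches 4 in one operation and ends with fluoride, which the chain survives. It pays for this with the labile silyl ether at O5.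

**Alternative 2:** The cut lies inside ring A (C4a–C5). The pyrone A4 is opened by Mg(OMe)2 in methanol, and the carbon between the two ketones closes onto the ester to give the allyl deoxybenzoin A3.
- Merits: the sequence is polyketide-like and needs no palladium and no halide. An allyl group is a sturdy handle through ring construction.
- Weak points: it builds a ring that can be bought as 1. The allyl group has only three carbons and neither the branch, the oxygen nor the stereocentre, so a separate multi-step and enantioselective elaboration would follow. Competing aldol modes of the open triketo ester also have to be suppressed.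
- Comparison: it avoids the hindered oxidative addition that the chosen plan must overcome. The chosen plan sets against this the formation of both chain bonds and the stereocentre in one step, in a route of five steps.

**Alternative 3:** The cut is the two C–O bonds of an oxirane on the prenyl group. The prenyl isoflavone A6 is epoxidised by the D-fructose-derived ketone catalyst with KHSO5 near pH 10.5 to the (R)-epoxide A5, which must then be isomerised to the allylic alcohol.
- Merits: prenyl isoflavones are easy to reach. Ketone-catalysed epoxidation of trisubstituted alkenes is broadly reliable in its facial selectivity, arguably more predictable than a conjunctive coupling on a new, hindered bromide. The catalyst is cheap.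
- Weak points: an epoxide next to a masked ortho phenol cyclises as soon as the silyl group is lost in the basic medium. The free 5-OH is ionised at that pH. The isomerisation must take a methyl proton and not a benzylic one.
- Comparison: the route is about one step longer. The chosen plan avoids the epoxide and the isomerisation because boron sits on C2'' with the alkene already formed. In stereochemical predictability Alternative 3 is the stronger plan, so a fully silylated version of it is kept as the fallback for the key step.

Key step: step 3

Assumption: the sense of induction of the ferrocenyl bis(phosphine) on this borate is not presumed; the ligand enantiomer that delivers R at C2'' is used (both enantiomers are commercial), and the configuration would be confirmed on alcohol 10 by Mosher ester analysis.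

## Route

Step 1
Reactants: 1 phloroglucinol; 2 2-(3-bromo-4-hydroxyphenyl)acetic acid
Product: 4 3'-bromogenistein [3-(3-bromo-4-hydroxyphenyl)-5,7-dihydroxy-4H-chromen-4-one], via deoxybenzoin 3 (not isolated)
Conditions: BF3·OEt2, 85 °C; then DMF, CH3SO2Cl, 50 to 90 °C; aq. NaOAc work-up
Reagents that add atoms: N,N-dimethylformamide (DMF), CN(C)C=O
Why: Friedel–Crafts acylation of symmetrical 1 by the BF3-activated acid gives 3 as its boron chelate; the Vilsmeier-type iminium salt from DMF and CH3SO2Cl then formylates the activated methylene and an ortho hydroxyl closes ring C with loss of dimethylamine. This one-flask isoflavone synthesis is well established for polyhydroxy deoxybenzoins, and the aryl bromide is inert to it.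

Step 2
Reactants: 4 3'-bromogenistein
Product: 5 3'-bromo-5,7,4'-tris(tert-butyldimethylsilyloxy)isoflavone
Conditions: tBuMe2SiOTf (3.6 equiv), 2,6-lutidine, CH2Cl2, 0 °C to rt; purification on Et3N-deactivated silica
Reagents that add atoms: tert-butyldimethylsilyl trifluoromethanesulfonate, CC(C)(C)[Si](C)(C)OS(=O)(=O)C(F)(F)F
Why: O-silylation with a silyl triflate and a hindered pyridine base caps all three phenols, including the hydrogen-bonded 5-OH that resists the silyl chloride; the bromide and the chromone are not touched.

Step 3
Reactants: 5 3'-bromo-5,7,4'-tris(tert-butyldimethylsilyloxy)isoflavone; 6 isopropenylboronic acid pinacol ester; 7 vinylmagnesium bromide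
Product: 9 (R)-allylic pinacol boronate of the tris-silylated isoflavone, via bromomagnesium borate 8 (not isolated)
Conditions: 6 (1.5 equiv), 7 (1.4 equiv), THF, 0 °C to rt; then 5, Pd(OAc)2 (3 mol%), (Sp,Sp)-1,1'-bis[bis(4-methoxy-3,5-dimethylphenyl)phosphino]-2,2'-bis[(R)-α-(dimethylamino)benzyl]ferrocene or its mirror image (3.6 mol%), NaOTf (3 equiv), THF/DMSO, 40 °C
Reagents that add atoms: none
Why: The step is an enantioselective three-component conjunctive cross-coupling of a Grignard-derived bis(alkenyl)borate with an aryl bromide, a known reaction type applied here to a new bromide. Oxidative addition of zerovalent palladium to the C3'–Br bond, followed by removal of bromide as NaBr by NaOTf, should give a cationic divalent arylpalladium species that coordinates the unsubstituted vinyl group of 8. This coordination triggers a 1,2-metallate shift in which the isopropenyl group moves from boron to the boron-bearing carbon on the face opposite palladium (C2''–C3''), the metal ends up on the terminal carbon, and reductive elimination then joins C3' to C1''; no ring is closed. The C2'' stereocentre is under catalyst control, since the chiral bis(phosphine) decides which face of the vinyl group palladium occupies and the anti shift translates that choice into R at C2''. The site selectivity that is needed comes from the 1,1-disubstituted isopropenyl group, which is a poor ligand for palladium and therefore migrates while the bare vinyl group accepts. The metallate shift must also outrun direct Suzuki transfer of an alkenyl group, which the chelating ligand and the cationic metal centre favour. The chromone should survive because the four-coordinate borate is not a carbon nucleophile toward C2 or C4 and 6 is kept in slight excess over 7, so that no free Grignard reagent meets 5. The ortho silyloxy group should slow oxidative addition without blocking it.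

Step 4
Reactants: 9 (R)-allylic pinacol boronate of the tris-silylated isoflavone
Product: 10 (R)-allylic alcohol of the tris-silylated isoflavone
Conditions: NaBO3·4H2O, THF/pH 7 phosphate buffer, 0 °C to rt
Reagents that add atoms: sodium perborate tetrahydrate, [Na+].[O-]OB=O.O.O.O.O
Why: Boronate oxidation: peroxide adds to boron and the C2''–B bond migrates to oxygen with retention, so R-9 should give R-10 without allylic transposition. The buffered, cold medium is meant to spare ring C and the aryl silyl ethers, and partial loss of a silyl group would be harmless because step 5 removes them all.

Step 5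
Reactants: 10 (R)-allylic alcohol of the tris-silylated isoflavone
Product: 11 5,7-dihydroxy-3-{4-hydroxy-3-[(2R)-2-hydroxy-3-methylbut-3-en-1-yl]phenyl}-4H-chromen-4-one (target)
Conditions: Bu4NF, AcOH (1:1, 3.5 equiv), THF, 0 °C
Reagents that add atoms: none
Why: Fluoride-mediated cleavage of the three aryl silyl ethers; acetic acid protonates the phenoxides as they form, so neither ring C nor the allylic alcohol beside the 4'-oxygen is exposed to base or to strong acid, and C2'' is not touched.

## Compound list

1 | phloroglucinol | Oc1cc(O)cc(O)c1 | starting material
2 | 2-(3-bromo-4-hydroxyphenyl)acetic acid | OC(=O)Cc1ccc(O)c(Br)c1 | starting material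
3 | 2-(3-bromo-4-hydroxyphenyl)-1-(2,4,6-trihydroxyphenyl)ethan-1-one (deoxybenzoin) | O=C(Cc1ccc(O)c(Br)c1)c1c(O)cc(O)cc1O | intermediate
4 | 3'-bromogenistein, 3-(3-bromo-4-hydroxyphenyl)-5,7-dihydroxy-4H-chromen-4-one | Oc1ccc(-c2coc3cc(O)cc(O)c3c2=O)cc1Br | intermediate
5 | 3'-bromo-5,7,4'-tris(tert-butyldimethylsilyloxy)isoflavone | Brc1cc(-c2coc3cc(O[Si](C)(C)C(C)(C)C)cc(O[Si](C)(C)C(C)(C)C)c3c2=O)ccc1O[Si](C)(C)C(C)(C)C | intermediate
6 | isopropenylboronic acid pinacol ester | CC(=C)B1OC(C)(C)C(C)(C)O1 | starting material
7 | vinylmagnesium bromide | C=C[Mg]Br | starting material
8 | bromomagnesium isopropenyl(vinyl)(pinacolato)borate | C=C[B-]1(C(C)=C)OC(C)(C)C(C)(C)O1.[Mg+]Br | intermediate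
9 | 5,7-bis(tert-butyldimethylsilyloxy)-3-{4-(tert-butyldimethylsilyloxy)-3-[(2R)-3-methyl-2-(4,4,5,5-tetramethyl-1,3,2-dioxaborolan-2-yl)but-3-en-1-yl]phenyl}-4H-chromen-4-one | C=C(C)[C@H](B1OC(C)(C)C(C)(C)O1)Cc1cc(-c2coc3cc(O[Si](C)(C)C(C)(C)C)cc(O[Si](C)(C)C(C)(C)C)c3c2=O)ccc1O[Si](C)(C)C(C)(C)C | intermediate
10 | 5,7-bis(tert-butyldimethylsilyloxy)-3-{4-(tert-butyldimethylsilyloxy)-3-[(2R)-2-hydroxy-3-methylbut-3-en-1-yl]phenyl}-4H-chromen-4-one | C=C(C)[C@H](O)Cc1cc(-c2coc3cc(O[Si](C)(C)C(C)(C)C)cc(O[Si](C)(C)C(C)(C)C)c3c2=O)ccc1O[Si](C)(C)C(C)(C)C | intermediate
11 | 5,7-dihydroxy-3-{4-hydroxy-3-[(2R)-2-hydroxy-3-methylbut-3-en-1-yl]phenyl}-4H-chromen-4-one | C=C(C)[C@H](O)Cc1cc(-c2coc3cc(O)cc(O)c3c2=O)ccc1O | target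

## Step count and least certain steps

Total: 5 steps. Longest linear sequence: 5 steps (1 and 2 to 4, 5, 9, 10, 11); 6 and 7 are purchased.

**Step 3 (key step).** The most likely failure is slow oxidative addition beside the bulky 4'-silyloxy group. Direct Suzuki transfer of an alkenyl group or decay of the borate could then overtake the metallate shift, and facial selectivity on this unprecedented bromide could erode. Leakage of free Grignard reagent onto C2 of the chromone is a second risk. The fallback sets out from 5 and gives up the boron chemistry. Stille coupling of 5 with tributyl(3-methylbut-2-en-1-yl)stannane (Pd(PPh3)4, DMF, 90 °C) should give the 3'-prenyl tris-silyl ether F1. Epoxidation of this alkene with the D-fructose-derived ketone catalyst and KHSO5 (K2CO3 buffer, MeCN/dimethoxymethane/water, 0 °C) should give the (R)-epoxide F2, with every phenol still silylated. Isomerisation of the epoxide with Al(OiPr)3 in toluene at reflux removes a methyl proton and opens the C3''–O bond; C2'' is untouched, and the route is rejoined at 10.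

**Step 4.** Hydroperoxide may add to C2 of the chromone (epoxidation or ring opening) in competition with attack at boron, and the mildly basic medium may strip the 7-O-silyl group and expose a phenoxide to the oxidant. The fallback sets out from 9 and changes both the boron species and the oxidant. KHF2 in aqueous methanol at rt converts the boronate into a trifluoroborate and removes the three aryl silyl ethers, giving the potassium trifluoroborate F3. A few minutes with the electrophilic oxidant KHSO5 in acetone/water at rt should then replace boron by hydroxyl with retention; this oxidant does not add to enones. The route is rejoined directly at 11, and step 5 is no longer needed.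

**Step 2.** Silylation of the hydrogen-bonded 5-OH may stop short, and the 5-O–Si bond, activated by the neighbouring carbonyl, may hydrolyse during purification. The fallback sets out from 4 and installs the fragile group last. tBuMe2SiCl and imidazole in DMF silylate only the two unchelated phenols and give the robust bis-silyl ether F4, which can be purified freely. Deprotonation of this phenol with NaN(SiMe3)2 in THF at −78 °C and capture of the phenoxide with tBuMe2SiOTf returns to 5, which is then used in step 3 without chromatography.

## Further compounds

F1 | step 3 | 5,7,4'-tris(tert-butyldimethylsilyloxy)-3'-(3-methylbut-2-en-1-yl)isoflavone | CC(C)=CCc1cc(-c2coc3cc(O[Si](C)(C)C(C)(C)C)cc(O[Si](C)(C)C(C)(C)C)c3c2=O)ccc1O[Si](C)(C)C(C)(C)C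
F2 | step 3 | 5,7,4'-tris(tert-butyldimethylsilyloxy)-3'-{[(2R)-3,3-dimethyloxiran-2-yl]methyl}isoflavone | CC1(C)O[C@@H]1Cc1cc(-c2coc3cc(O[Si](C)(C)C(C)(C)C)cc(O[Si](C)(C)C(C)(C)C)c3c2=O)ccc1O[Si](C)(C)C(C)(C)C
F3 | step 4 | potassium {(2R)-1-[5-(5,7-dihydroxy-4-oxo-4H-chromen-3-yl)-2-hydroxyphenyl]-3-methylbut-3-en-2-yl}trifluoroborate | C=C(C)[C@H]([B-](F)(F)F)Cc1cc(-c2coc3cc(O)cc(O)c3c2=O)ccc1O.[K+]
F4 | step 2 | 3'-bromo-7,4'-bis(tert-butyldimethylsilyloxy)-5-hydroxyisoflavone | Brc1cc(-c2coc3cc(O[Si](C)(C)C(C)(C)C)cc(O)c3c2=O)ccc1O[Si](C)(C)C(C)(C)C
A1 | alternative 1 | 3'-bromo-5,7,4'-trimethoxyisoflavone | COc1cc(OC)c2c(c1)occ(-c1ccc(OC)c(Br)c1)c2=O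
A2 | alternative 1 | (Z)-2-(3-bromo-4-methoxyphenyl)-3-(3,5-dimethoxyphenoxy)acrylic acid | COc1cc(OC)cc(O/C=C(/c2ccc(OC)c(Br)c2)C(=O)O)c1
A3 | alternative 2 | 2-(3-allyl-4-hydroxyphenyl)-1-(2,4,6-trihydroxyphenyl)ethanone | C=CCc1cc(CC(=O)c2c(O)cc(O)cc2O)ccc1O
A4 | alternative 2 | 6-[3-(3-allyl-4-hydroxyphenyl)-2-oxopropyl]-4-hydroxy-2H-pyran-2-one | C=CCc1cc(CC(=O)Cc2cc(O)cc(=O)o2)ccc1O
A5 | alternative 3 | 3'-{[(2R)-3,3-dimethyloxiran-2-yl]methyl}-5-hydroxy-7,4'-bis(triisopropylsilyloxy)isoflavone | CC1(C)O[C@@H]1Cc1cc(-c2coc3cc(O[Si](C(C)C)(C(C)C)C(C)C)cc(O)c3c2=O)ccc1O[Si](C(C)C)(C(C)C)C(C)C
A6 | alternative 3 | 5-hydroxy-3'-(3-methylbut-2-en-1-yl)-7,4'-bis(triisopropylsilyloxy)isoflavone | CC(C)=CCc1cc(-c2coc3cc(O[Si](C(C)C)(C(C)C)C(C)C)cc(O)c3c2=O)ccc1O[Si](C(C)C)(C(C)C)C(C)C
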